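**Plan**
1. Retrosynthesis: the γ-lactone C12–O bond is cut first (oxidative lactonisation of a C6,C12-diol), then the 1,10-epoxide oxygen (epoxidation of a Z-C1=C10 alkene), then C1=C10 itself by re-inserting sulfur, so the ten-membered carbocycle comes from an eleven-membered thiacycle (C1–S–C10) that loses SO2.
2. Enabling feature: the cis-1,10-epoxide on the cyclodecene ring is the retron of a Z-trisubstituted C1=C10 alkene whose neighbours C2 and C9 are the only unfunctionalised ring methylenes, so a sulfonyl bridge between C1 and C10 has no β-leaving group; C8–C10 with the C10 methyl then map onto crotonaldehyde.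
3. The thiacycle is cut at C7–C8 (intramolecular allylchromium addition), S–C10 (thia-Michael), S–C1 (thioacetate displacement), C5–C6 (alkenylchromium plus enal) and C4–CH3 (carbomagnesiation of a propargylic alcohol).
4. Forward: C1–C5 alkynol, Z-iodoalkene, C5–C6 coupling, sulfur and crotonaldehyde, eleven-membered ring by C7–C8 closure, sulfone, contraction to the ten-membered ring, then ester, epoxide, desilylation and the lactone ring last.
5. Stereochemistry: C3 by Noyori transfer hydrogenation; Z-C4=C5 by chelate-controlled anti-carbomagnesiation; C6 by ligand-controlled Ni/Cr coupling; C7 and C8 in the macrocyclisation (chair transition state, face set by C6); Z-C1=C10 by the ring during the contraction; epoxide face by the Shi ketone.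

Key step: step 16

Remarks on the chemistry.
- Atom numbers are germacrane numbers of the target: ring C1–C10 (C1/C10 epoxide, C3 carbinol, C4=C5, C6 lactone carbinol, C7, C8 ester carbon), C11–C13 lactone carbons, C14 methyl on C10, C15 methyl on C4.
- The sulfur-bearing carbon C10 of 20–27 is formed without control and carried as both epimers; it becomes sp2 in step 16.
- Compounds 17 and 19–23 are carried as a mixture of C7=C11 geometric isomers, which converge in step 14.
- In step 7 the ligand is written as its (S)-enantiomer; the enantiomer used is the one that directs the alkenyl group to the Si face of 11 (both are available from valinol).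

**Route**

Step 1
Reactants: 1 3-chloropropanoyl chloride; 2 bis(trimethylsilyl)acetylene
Product: 3 5-chloro-1-(trimethylsilyl)pent-1-yn-3-one
Conditions: AlCl3, CH2Cl2, 0 °C
Reagents that add atoms: none
Why: Friedel–Crafts-type acylation of the bis-silyl alkyne with ipso-desilylation should give the alkynyl ketone, the remaining silyl group protecting the alkyne terminus.

Step 2
Reactants: 3 5-chloro-1-(trimethylsilyl)pent-1-yn-3-one
Product: 4 (3S)-5-chloro-1-(trimethylsilyl)pent-1-yn-3-ol
Conditions: Ru[(S,S)-TsNCH(Ph)CH(Ph)NH](p-cymene) (1 mol %), i-PrOH, rt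
Reagents that add atoms: none
Why: Noyori asymmetric transfer hydrogenation of an alkynyl ketone under base-free conditions should deliver hydride to one carbonyl face, the (S,S)-catalyst setting the (S)-carbinol (C3) without exposing the β-chloro ketone to base.

Step 3
Reactants: 4 (3S)-5-chloro-1-(trimethylsilyl)pent-1-yn-3-ol
Product: 5 (3S)-5-chloropent-1-yn-3-ol
Conditions: K2CO3 (0.2 equiv), MeOH, 0 °C
Reagents that add atoms: none
Why: Methoxide-catalysed protodesilylation of the alkynylsilane should free the terminal alkyne without touching the alcohol or the primary chloride.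

Step 4
Reactants: 5 (3S)-5-chloropent-1-yn-3-ol
Product: 7 (1Z,3S)-5-chloro-1-iodo-2-methylpent-1-en-3-ol, via alkenylmagnesium alkoxide 6 (not isolated)
Conditions: MeMgBr (3.5 equiv), CuI (0.2 equiv), THF/Et2O, −10 °C to rt; then I2, −40 to 0 °C
Reagents that add atoms: methylmagnesium bromide, C[Mg]Br; iodine, II
Why: Copper-catalysed anti-carbomagnesiation of the propargylic alkoxide should place methyl on C4 and magnesium on C5 cis to the carbinol through a five-membered chelate, and iodinolysis with retention then fixes the Z-trisubstituted C4=C5 geometry.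

Step 5
Reactants: 7 (1Z,3S)-5-chloro-1-iodo-2-methylpent-1-en-3-ol
Product: 8 tert-butyl{[(1Z,3S)-5-chloro-1-iodo-2-methylpent-1-en-3-yl]oxy}dimethylsilane
Conditions: TBSCl, imidazole, DMF, rt
Reagents that add atoms: tert-butyldimethylsilyl chloride, CC(C)(C)[Si](C)(C)Cl
Why: Standard silylation of the secondary allylic alcohol protects C3–OH for the organometallic steps.

Step 6
Reactants: 9 2,2-dimethyl-1,3-dioxan-5-one; 10 (triphenylphosphoranylidene)acetaldehyde
Product: 11 2-(2,2-dimethyl-1,3-dioxan-5-ylidene)acetaldehyde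
Conditions: toluene, 80 °C
Reagents that add atoms: none
Why: Wittig olefination of the activated α,α′-dialkoxy ketone with the stabilised formyl ylide should give the enal, and the symmetry of the dioxane removes any question of alkene geometry.

Step 7
Reactants: 8 silyl ether of the Z-iodoalkene; 11 2-(2,2-dimethyl-1,3-dioxan-5-ylidene)acetaldehyde
Product: 13 (2R,3Z,5S)-5-[(tert-butyldimethylsilyl)oxy]-7-chloro-1-(2,2-dimethyl-1,3-dioxan-5-ylidene)-4-methylhept-3-en-2-ol, via alkenylchromium dichloride 12 (not isolated)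
Conditions: CrCl2 (3 equiv), NiCl2 (2 mol %), (S)-N-[2-(4-isopropyl-4,5-dihydro-1,3-oxazol-2-yl)-6-methylphenyl]methanesulfonamide (3.3 equiv), Et3N, THF, rt; aqueous work-up
Reagents that add atoms: none
Why: Nozaki–Hiyama–Kishi coupling, in which nickel-catalysed activation of the alkenyl iodide and transmetalation to trivalent chromium keep the Z geometry, and the sulfonamide-bound alkenylchromium should add 1,2 to the Si face of the enal to set C6 under reagent control.

Step 8
Reactants: 13 allylic alcohol from step 7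
Product: 14 C6 tert-butyldimethylsilyl ether of 13 (bis-silyl ether, C1 chloride, dioxane intact)
Conditions: TBSOTf, 2,6-lutidine, CH2Cl2, −78 °C
Reagents that add atoms: tert-butyldimethylsilyl trifluoromethanesulfonate, CC(C)(C)[Si](C)(C)OS(=O)(=O)C(F)(F)F
Why: Silyl triflate under buffered conditions should protect the acid-sensitive doubly allylic C6–OH without ionisation.

Step 9
Reactants: 14 bis-silyl ether chloride
Product: 15 S-acetyl thioester (14 with Cl at C1 replaced by SAc)
Conditions: KSAc, NaI (0.1 equiv), DMF, 50 °C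
Reagents that add atoms: potassium thioacetate, CC(=O)[S-].[K+]
Why: SN2 displacement of the primary chloride by thioacetate (iodide catalysis) should introduce sulfur at C1 in masked form.

Step 10
Reactants: 15 S-acetyl thioester
Product: 16 2-alkylidenepropane-1,3-diol (15 without the isopropylidene group; C12–OH and C13–OH free)
Conditions: PPTS (0.1 equiv), MeOH, 0 °C to rt
Reagents that add atoms: none
Why: Acid-catalysed transacetalisation to methanol should remove only the isopropylidene acetal, the secondary silyl ethers and the thioester being stable to pyridinium tosylate.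

Step 11
Reactants: 16 diol
Product: 17 mono-TBS ether of 16 at one primary hydroxyl (either C7=C11 isomer)
Conditions: TBSCl (1.0 equiv), imidazole, CH2Cl2, −20 °C; bis-silyl ether and diol recycled
Reagents that add atoms: tert-butyldimethylsilyl chloride, CC(C)(C)[Si](C)(C)Cl
Why: Mono-silylation of the diol should favour the hydroxymethyl group trans to the bulky C6 substituent, and either regioisomer is usable because both give the same allylchromium species in step 14.

Step 12
Reactants: 17 mono-TBS thioacetate; 18 (E)-but-2-enal (crotonaldehyde)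
Product: 20 3-(alkylsulfanyl)butanal (C1–S–C10 sulfide with C8 aldehyde and free C13–OH; both C10 epimers), via thiol 19 (not isolated)
Conditions: K2CO3, degassed MeOH, 0 °C; then AcOH to neutral, crotonaldehyde (2 equiv), Et3N (0.1 equiv), 0 °C
Reagents that add atoms: none
Why: Methanolysis of the thioester liberates the thiol, which should undergo thia-Michael addition to crotonaldehyde faster than any other process, the new centre C10 being left uncontrolled because it is destroyed in step 16.

Step 13
Reactants: 20 sulfide aldehyde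
Product: 22 allylic chloride seco-aldehyde, via allylic mesylate 21 (not isolated)
Conditions: MsCl, 2,4,6-collidine, LiCl, DMF, 0 °C
Reagents that add atoms: lithium chloride, [Li+].[Cl-]
Why: Mesylation of the primary allylic alcohol and in situ SN2 displacement by chloride should give the allylic chloride without touching the aldehyde or the sulfide.

Step 14
Reactants: 22 allylic chloride seco-aldehyde
Product: 24 eleven-membered thiacycle alcohol (ring S, C1–C10; C8–OH; C3 and C6 O-TBS; C7 bearing 3-(TBS-oxy)prop-1-en-2-yl; C3, C6, C7, C8 configured as in the target), via allylchromium dichloride 23 (not isolated)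
Conditions: CrCl2 (8 equiv), NaI (0.2 equiv), THF/DMF 4:1, slow addition to 0.003 M, rt
Reagents that add atoms: none
Why: Intramolecular Nozaki–Hiyama allylation in which the allylchromium adds through its γ-carbon C7 in a chair Zimmerman–Traxler transition state, which should give the anti C7/C8 relationship, while the C6 stereocentre (C6–H eclipsing the allyl plane, attack anti to the silyloxy group) should set the C7 face as the eleven-membered ring closes.

Step 15
Reactants: 24 thiacycle alcohol
Product: 25 cyclic sulfone (S-dioxide of 24)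
Conditions: (NH4)6Mo7O24·4H2O (0.1 equiv), 30% H2O2 (3 equiv), EtOH, 0 °C to rt
Reagents that add atoms: hydrogen peroxide, OO
Why: Molybdate-catalysed peroxide oxidation of a sulfide to the sulfone is chemoselective in the presence of alkenes, a free alcohol and silyl ethers.

Step 16
Reactants: 25 cyclic sulfone
Product: 28 (1(10)Z,4Z)-cyclodecadiene alcohol (ten-membered carbocycle; C8–OH; C3 and C6 O-TBS; C7 side chain as in 24), via bromo sulfone 26 (not isolated), via episulfone 27 (not isolated)
Conditions: CBr2F2 (5 equiv), KOH on Al2O3 (excess), t-BuOH/CH2Cl2, 0 °C to rt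
Reagents that add atoms: none
Why: Ramberg–Bäcklund reaction in its one-flask halogenative form: KOH deprotonates the sulfone at the less hindered α-methylene C1 and the carbanion is brominated by CBr2F2 to give 26, a second deprotonation at C10 displaces bromide in a 3-exo-tet closure to the thiirane 1,1-dioxide 27, and cheletropic loss of SO2 from this bicyclic episulfone leaves the C1=C10 bond, so the eleven-membered thiacycle contracts to the ten-membered carbocycle by deletion of sulfur. The closest known reaction type is the Ramberg–Bäcklund ring contraction of medium and large cyclic sulfones to cycloalkenes. No new stereocentre is formed and both C10 epimers of 25 converge; the one new stereo-element, the C1=C10 geometry, is controlled by the ring, because only the cis-fused episulfone (C2 and C9 on the same side) is easily accommodated and a trans-cyclodecene is markedly more strained, which should give the Z alkene that the cis-epoxide requires. The step needs clean α-sulfonyl deprotonation and halogenation without β-elimination, and the substrate secures this because C2 and C9 are unfunctionalised methylenes, the oxygens at C3, C6 and C12 are silyl ethers, the C8 hydroxyl is only an alkoxide under the conditions, and no carbonyl group is present until step 20. The difluorocarbene released from CBr2F2 should be consumed by the alcoholic hydroxide and not add to the alkenes at this temperature.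

Step 17
Reactants: 28 cyclodecadiene alcohol
Product: 29 C8 isobutyrate of 28
Conditions: isobutyryl chloride, DMAP (0.2 equiv), pyridine, CH2Cl2, 0 °C to rt
Reagents that add atoms: 2-methylpropanoyl chloride, CC(C)C(Cl)=O
Why: DMAP-catalysed acylation of the only free hydroxyl installs the C8 ester with retention at C8.

Step 18
Reactants: 29 C8 isobutyrate
Product: 30 (1R,10S)-1,10-epoxide of 29
Conditions: D-fructose-derived Shi ketone (1,2:4,5-di-O-isopropylidene-β-D-erythro-2,3-hexodiulo-2,6-pyranose, 0.3 equiv), Oxone, K2CO3, Bu4NHSO4, MeCN/CH2(OMe)2/aqueous Na2B4O7 buffer, 0 °C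
Reagents that add atoms: potassium peroxymonosulfate (Oxone), [K+].[O-]S(=O)(=O)OO
Why: Shi epoxidation, in which the chiral dioxirane should attack the most electron-rich alkene C1=C10 (C4=C5 is deactivated and shielded by two allylic silyloxy groups, C11=C13 is only 1,1-disubstituted) through the spiro transition state that delivers oxygen to the face giving (1R,10S), the same sense as for 1-arylcycloalkenes.

Step 19
Reactants: 30 epoxide
Product: 31 triol (C3–OH, C6–OH, C12–OH; epoxide and C8 isobutyrate intact)
Conditions: HF·pyridine, pyridine, THF, 0 °C to rt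
Reagents that add atoms: none
Why: Buffered fluoride cleavage of the three silyl ethers under mildly acidic conditions should avoid both C8-to-C6 acyl migration and opening of the epoxide.

Step 20
Reactants: 31 triol
Product: 34 CNP0261225.1, via enal 32 (not isolated), via lactol 33 (not isolated)
Conditions: TEMPO (0.2 equiv), PhI(OAc)2 (3 equiv), CH2Cl2, rt
Reagents that add atoms: none
Why: Oxoammonium (TEMPO) oxidation is selective for the primary allylic alcohol, and the resulting aldehyde should be trapped by the C6 hydroxyl as a five-membered lactol that is oxidised on to the trans-fused α-methylene γ-lactone while the secondary C3 alcohol reacts much more slowly.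

**Compound list**
1 | 3-chloropropanoyl chloride | O=C(Cl)CCCl | starting material
2 | bis(trimethylsilyl)acetylene | C[Si](C)(C)C#C[Si](C)(C)C | starting material
3 | 5-chloro-1-(trimethylsilyl)pent-1-yn-3-one | C[Si](C)(C)C#CC(=O)CCCl | intermediate
4 | (3S)-5-chloro-1-(trimethylsilyl)pent-1-yn-3-ol | C[Si](C)(C)C#C[C@@H](O)CCCl | intermediate
5 | (3S)-5-chloropent-1-yn-3-ol | C#C[C@@H](O)CCCl | intermediate
6 | bromomagnesium alkoxide of (1Z,3S)-1-(bromomagnesio)-5-chloro-2-methylpent-1-en-3-ol | Br[Mg]/C=C(/C)[C@@H](O[Mg]Br)CCCl | intermediate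
7 | (1Z,3S)-5-chloro-1-iodo-2-methylpent-1-en-3-ol | I/C=C(/C)[C@@H](O)CCCl | intermediate
8 | tert-butyl{[(1Z,3S)-5-chloro-1-iodo-2-methylpent-1-en-3-yl]oxy}dimethylsilane | I/C=C(/C)[C@@H](O[Si](C)(C)C(C)(C)C)CCCl | intermediate
9 | 2,2-dimethyl-1,3-dioxan-5-one | CC1(C)OCC(=O)CO1 | starting material
10 | (triphenylphosphoranylidene)acetaldehyde | O=CC=P(c1ccccc1)(c1ccccc1)c1ccccc1 | starting material
11 | 2-(2,2-dimethyl-1,3-dioxan-5-ylidene)acetaldehyde | CC1(C)OCC(=CC=O)CO1 | intermediate
12 | alkenylchromium dichloride from 8 (CrCl2 in place of I) | Cl[Cr](Cl)/C=C(/C)[C@@H](O[Si](C)(C)C(C)(C)C)CCCl | intermediate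
13 | (2R,3Z,5S)-5-[(tert-butyldimethylsilyl)oxy]-7-chloro-1-(2,2-dimethyl-1,3-dioxan-5-ylidene)-4-methylhept-3-en-2-ol | CC1(C)OCC(=C[C@@H](O)/C=C(/C)[C@@H](O[Si](C)(C)C(C)(C)C)CCCl)CO1 | intermediate
14 | C6 TBS ether of 13 | CC1(C)OCC(=C[C@@H](O[Si](C)(C)C(C)(C)C)/C=C(/C)[C@@H](O[Si](C)(C)C(C)(C)C)CCCl)CO1 | intermediate
15 | S-acetyl thioester (14 with SAc at C1) | CC1(C)OCC(=C[C@@H](O[Si](C)(C)C(C)(C)C)/C=C(/C)[C@@H](O[Si](C)(C)C(C)(C)C)CCSC(C)=O)CO1 | intermediate
16 | diol (15 without isopropylidene) | OCC(CO)=C[C@@H](O[Si](C)(C)C(C)(C)C)/C=C(/C)[C@@H](O[Si](C)(C)C(C)(C)C)CCSC(C)=O | intermediate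
17 | mono-TBS ether of 16 (C7=C11 isomer mixture) | CC(C)(C)[Si](C)(C)OCC(CO)=C[C@@H](O[Si](C)(C)C(C)(C)C)/C=C(/C)[C@@H](O[Si](C)(C)C(C)(C)C)CCSC(C)=O | intermediate
18 | (E)-but-2-enal (crotonaldehyde) | C/C=C/C=O | starting material
19 | thiol from 17 | CC(C)(C)[Si](C)(C)OCC(CO)=C[C@@H](O[Si](C)(C)C(C)(C)C)/C=C(/C)[C@@H](O[Si](C)(C)C(C)(C)C)CCS | intermediate
20 | sulfide aldehyde (3-(alkylsulfanyl)butanal; both C10 epimers) | CC(C)(C)[Si](C)(C)OCC(CO)=C[C@@H](O[Si](C)(C)C(C)(C)C)/C=C(/C)[C@@H](O[Si](C)(C)C(C)(C)C)CCSC(C)CC=O | intermediate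
21 | allylic mesylate of 20 | CC(C)(C)[Si](C)(C)OCC(COS(C)(=O)=O)=C[C@@H](O[Si](C)(C)C(C)(C)C)/C=C(/C)[C@@H](O[Si](C)(C)C(C)(C)C)CCSC(C)CC=O | intermediate
22 | allylic chloride seco-aldehyde | CC(C)(C)[Si](C)(C)OCC(CCl)=C[C@@H](O[Si](C)(C)C(C)(C)C)/C=C(/C)[C@@H](O[Si](C)(C)C(C)(C)C)CCSC(C)CC=O | intermediate
23 | allylchromium dichloride from 22 | CC(C)(C)[Si](C)(C)OCC(C[Cr](Cl)Cl)=C[C@@H](O[Si](C)(C)C(C)(C)C)/C=C(/C)[C@@H](O[Si](C)(C)C(C)(C)C)CCSC(C)CC=O | intermediate
24 | eleven-membered thiacycle alcohol | C=C(CO[Si](C)(C)C(C)(C)C)[C@H]1[C@H](O)CC(C)SCC[C@H](O[Si](C)(C)C(C)(C)C)/C(C)=C\[C@@H]1O[Si](C)(C)C(C)(C)C | intermediate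
25 | cyclic sulfone of 24 | C=C(CO[Si](C)(C)C(C)(C)C)[C@H]1[C@H](O)CC(C)S(=O)(=O)CC[C@H](O[Si](C)(C)C(C)(C)C)/C(C)=C\[C@@H]1O[Si](C)(C)C(C)(C)C | intermediate
26 | α-bromo sulfone (Br at C1) | C=C(CO[Si](C)(C)C(C)(C)C)[C@H]1[C@H](O)CC(C)S(=O)(=O)C(Br)C[C@H](O[Si](C)(C)C(C)(C)C)/C(C)=C\[C@@H]1O[Si](C)(C)C(C)(C)C | intermediate
27 | episulfone (thiirane 1,1-dioxide fused at C1–C10) | C=C(CO[Si](C)(C)C(C)(C)C)[C@H]1[C@H](O)CC2(C)C(C[C@H](O[Si](C)(C)C(C)(C)C)/C(C)=C\[C@@H]1O[Si](C)(C)C(C)(C)C)S2(=O)=O | intermediate
28 | (1(10)Z,4Z)-cyclodecadiene alcohol | C=C(CO[Si](C)(C)C(C)(C)C)[C@H]1[C@H](O)C/C(C)=C\C[C@H](O[Si](C)(C)C(C)(C)C)/C(C)=C\[C@@H]1O[Si](C)(C)C(C)(C)C | intermediate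
29 | C8 isobutyrate of 28 | C=C(CO[Si](C)(C)C(C)(C)C)[C@H]1[C@H](OC(=O)C(C)C)C/C(C)=C\C[C@H](O[Si](C)(C)C(C)(C)C)/C(C)=C\[C@@H]1O[Si](C)(C)C(C)(C)C | intermediate
30 | (1R,10S)-1,10-epoxide of 29 | C=C(CO[Si](C)(C)C(C)(C)C)[C@H]1[C@H](OC(=O)C(C)C)C[C@]2(C)O[C@@H]2C[C@H](O[Si](C)(C)C(C)(C)C)/C(C)=C\[C@@H]1O[Si](C)(C)C(C)(C)C | intermediate
31 | triol (C3, C6, C12 hydroxyls) | C=C(CO)[C@H]1[C@H](OC(=O)C(C)C)C[C@]2(C)O[C@@H]2C[C@H](O)/C(C)=C\[C@@H]1O | intermediate
32 | C12 enal | C=C(C=O)[C@H]1[C@H](OC(=O)C(C)C)C[C@]2(C)O[C@@H]2C[C@H](O)/C(C)=C\[C@@H]1O | intermediate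
33 | lactol (C12 hemiacetal with O6) | C=C1C(O)O[C@H]2/C=C(/C)[C@@H](O)C[C@H]3O[C@@]3(C)C[C@@H](OC(=O)C(C)C)[C@H]12 | intermediate
34 | CNP0261225.1 | C=C1C(=O)O[C@H]2/C=C(/C)[C@@H](O)C[C@H]3O[C@@]3(C)C[C@@H](OC(=O)C(C)C)[C@H]12 | target

**Step count and risks**
Total step count: 20. Longest linear sequence: 19 (steps 1–5 and 7–20; step 6 is a one-step branch).

Steps most likely to fail:

1. Step 14. Oligomerisation may compete with closure of the eleven-membered ring, and the ring-forming transition state may override the facial control at C7 by the C6 silyloxy group. Fallback, setting out from 14 and returning at 24: the C7–C8 bond is made intermolecularly and the ring is closed at sulfur. The isopropylidene group of 14 is removed (PPTS, MeOH) to give the chloro diol F1, which is mono-silylated (TBSCl, imidazole) to the mono-TBS ether F2. Mesylation and chloride displacement (MsCl, collidine, LiCl) through the allylic mesylate F3 give the bis-chloride F4. Thioacetic acid is added to crotonaldehyde 18 to give 3-(acetylsulfanyl)butanal F5. CrCl2 in THF reduces only the allylic chloride of F4, and the allylchromium dichloride F6 adds to F5 to give the acyclic anti homoallylic alcohol thioacetate F7, with C7 and C8 set without ring constraint. Methanolysis (K2CO3, MeOH) gives the thiol F8, which closes the ring by intramolecular S-alkylation at C1 (Cs2CO3, DMF, high dilution) to give 24.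

2. Step 16. Multiple bromination at the C1 methylene, slow 1,3-elimination at the tertiary C10 centre, or alkoxide and carbene side reactions may divert the sulfone from clean extrusion. Fallback, setting out from 25 and returning at 28: the C1–C10 bond is made by oxidative coupling and not by halogenation and displacement. The sulfone 25 is treated with n-BuLi (3.3 equiv, THF, −78 °C) to give the lithium alkoxide α,α′-dilithio sulfone F9, which is oxidised with CuCl2 to the episulfone 27; this loses SO2 on warming to give 28.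

3. Step 18. Epoxidation of C11=C13 may compete, or the ring's own facial bias may be mismatched with the chiral dioxirane. Fallback, setting out from 28 and returning at 30: oxygen is delivered by the substrate and not by a chiral reagent. The free homoallylic C8–OH of 28 directs epoxidation (VO(acac)2 cat., t-BuOOH, CH2Cl2, 0 °C) to the syn face of C1=C10 to give the epoxy alcohol F10, which is then acylated (isobutyryl chloride, DMAP, pyridine) to 30.

Further compounds
F1 | step 14 | chloro diol (14 without the isopropylidene group) | OCC(CO)=C[C@@H](O[Si](C)(C)C(C)(C)C)/C=C(/C)[C@@H](O[Si](C)(C)C(C)(C)C)CCCl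
F2 | step 14 | mono-TBS ether of F1 | CC(C)(C)[Si](C)(C)OCC(CO)=C[C@@H](O[Si](C)(C)C(C)(C)C)/C=C(/C)[C@@H](O[Si](C)(C)C(C)(C)C)CCCl
F3 | step 14 | allylic mesylate of F2 | CC(C)(C)[Si](C)(C)OCC(COS(C)(=O)=O)=C[C@@H](O[Si](C)(C)C(C)(C)C)/C=C(/C)[C@@H](O[Si](C)(C)C(C)(C)C)CCCl
F4 | step 14 | bis-chloride (allylic chloride, C1 chloride) | CC(C)(C)[Si](C)(C)OCC(CCl)=C[C@@H](O[Si](C)(C)C(C)(C)C)/C=C(/C)[C@@H](O[Si](C)(C)C(C)(C)C)CCCl
F5 | step 14 | 3-(acetylsulfanyl)butanal | CC(=O)SC(C)CC=O
F6 | step 14 | allylchromium dichloride from F4 | CC(C)(C)[Si](C)(C)OCC(C[Cr](Cl)Cl)=C[C@@H](O[Si](C)(C)C(C)(C)C)/C=C(/C)[C@@H](O[Si](C)(C)C(C)(C)C)CCCl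
F7 | step 14 | acyclic anti homoallylic alcohol thioacetate | C=C(CO[Si](C)(C)C(C)(C)C)[C@@H]([C@H](O)CC(C)SC(C)=O)[C@@H](O[Si](C)(C)C(C)(C)C)/C=C(/C)[C@@H](O[Si](C)(C)C(C)(C)C)CCCl
F8 | step 14 | thiol from F7 | C=C(CO[Si](C)(C)C(C)(C)C)[C@@H]([C@H](O)CC(C)S)[C@@H](O[Si](C)(C)C(C)(C)C)/C=C(/C)[C@@H](O[Si](C)(C)C(C)(C)C)CCCl
F9 | step 16 | lithium alkoxide α,α′-dilithio sulfone from 25 | C=C(CO[Si](C)(C)C(C)(C)C)[C@H]1[C@H](O[Li])CC(C)([Li])S(=O)(=O)C([Li])C[C@H](O[Si](C)(C)C(C)(C)C)/C(C)=C\[C@@H]1O[Si](C)(C)C(C)(C)C
F10 | step 18 | (1R,10S)-epoxy alcohol from 28 | C=C(CO[Si](C)(C)C(C)(C)C)[C@H]1[C@H](O)C[C@]2(C)O[C@@H]2C[C@H](O[Si](C)(C)C(C)(C)C)/C(C)=C\[C@@H]1O[Si](C)(C)C(C)(C)C
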